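## The problem

The target 18 is a diarylheptanoid folded into an oxane. O1 bridges C2, which carries ring A (4-hydroxy-3-methoxyphenyl), and C6, which carries the chain C7–C8 to ring B (a second 4-hydroxy-3-methoxyphenyl); C4 bears a hydroxyl. All three stereocentres are S: the substituents on C2 and C6 are cis (both equatorial) and the C4 hydroxyl is trans to both, hence axial. The axial hydroxyl is the awkward element, since a Prins closure or a small-hydride reduction of an oxan-4-one would deliver the equatorial epimer. It is therefore better to let C4 control the other centres than to make it last. Read along the open chain, the C4 oxygen is 1,3-syn to the oxygens on C2 and C6, so 18 is the cyclic ether of an all-syn 1,3,5-triol. C4 can set C6 by a chelation-controlled ketone reduction, and C2, a benzylic carbon on a para-oxygenated ring, can be set thermodynamically during ring closure. The sensitive groups are the two guaiacol-type phenols (acidic, easily oxidised), the ring C2–O1 bond (a benzylic ether that ionises in acid and can be hydrogenolysed) and any β-hydroxy ketone met on the way. The enabling feature is that C3–C4–C5 with oxygen on C4 is the skeleton of epichlorohydrin, while C2 and C6, both bound to O1, are at the carbonyl level in the open chain and can each enter as an acyl anion equivalent.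

## Retrosynthesis

**18 from 17.** The phenols are masked as benzyl ethers in 17. Benzyl survives organolithiums, catalytic BF3·OEt2, MeI, borohydride and catalytic acid, and is removed without acid or base. The forward step must cleave two ArO–CH2Ph bonds while sparing the ring C2–O1 bond.

**17 from 16.** The ring is opened at O1–C2 to give triol 16. Cutting O1–C6 instead would need an SN2 inversion at an unactivated secondary carbon and a sulfonate. Cutting O1–C2 uses the para-benzyloxybenzylic cation, needs no activating group, and leaves C4 and C6 untouched. The configuration at the benzylic carbon of 16 then no longer matters, because the closure settles as the 2,6-diequatorial ether. The forward reaction must ionise only the benzylic hydroxyl.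

**16 from 14.** The C–H bonds at C2 and C6 are removed to give hydroxy dione 14, reduced through its C4 diethylborinate 15. The syn relation between the C4 and C6 oxygens is what a boron-chelate-controlled reduction gives; an anti-selective reduction would lead to the all-equatorial epimer. Only C4 remains as a stereocentre. The forward step must reduce the C6 carbonyl while it is held in the chelate.

**14 from 13.** Both carbonyls are masked as 1,3-dithianes in 13. This turns C2 and C6 into carbons that can be nucleophiles. The forward step must release a β-hydroxy-1,5-dione without dehydration or retro-aldol cleavage.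

**13 from 3, 8 and 7 (key disconnection).** C2–C3 and C5–C6 are cut, giving aryl dithiane 3, alkyl dithiane 7 and (R)-epichlorohydrin 8.
- An aldol cut of 14 at C3–C4 or C4–C5 would require an asymmetric methyl ketone aldol to create C4. Here C4 is bought, and the two bonds are made by the same well-known reaction in one flask.
- Lithiated 3 (9) opens 8 at the oxirane CH2, alkoxide 10 closes to oxirane 11, and lithiated 7 (12) opens 11.
- The order is fixed by configuration: with (R)-8 the first nucleophile enters at the oxirane CH2 and the second at the former chloromethyl carbon, so adding the aryl dithiane first gives (S)-13.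
- The order is also sensible by reactivity: the less reactive, aryl-stabilised anion meets the more reactive electrophile 8, and the more nucleophilic alkyl dithiane anion meets the less reactive oxirane 11.
- The step must give oxirane opening, not chloride displacement, and terminal attack both times.

**3 from 1 and 2; 7 from 6 and 2; 6 from 5 from 4.** Both dithianes come from aldehydes and propane-1,3-dithiol 2. Aldehyde 1 (O-benzylvanillin) is purchased. Aldehyde 6 comes from dihydroferulic acid 4 by double benzylation to 5 and partial reduction.

## Roads not taken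

**Alternative 1:** The ring is cut at C5–C6 and O1–C2, a hetero-Diels–Alder retron.
- Forward step: (E)-1-(4-benzyloxy-3-methoxyphenyl)-3-(triethylsilyloxy)buta-1,3-diene A1 and aldehyde 6 would be joined by the chloro chromium complex (trivalent chromium) of the tridentate Schiff base from cis-1-amino-2-indanol and 3-(1-adamantyl)-5-methylsalicylaldehyde. The product is the cis dihydropyran (2S,6S)-2-(4-benzyloxy-3-methoxyphenyl)-6-[2-(4-benzyloxy-3-methoxyphenyl)ethyl]-4-(triethylsilyloxy)-5,6-dihydro-2H-pyran A2. Desilylation to oxanone A3, equatorial-face reduction with LiBH(s-Bu)3 to 17 and hydrogenolysis would finish the synthesis.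
- Merits: the ring and the C2 and C6 centres form in one catalytic step, the route is convergent, it shares aldehyde 6, and it is about two steps shorter than the chosen route. In step count and in catalytic use of chirality it is the better road.
- Weak points: a diene ending in a donor aryl group is conjugated and less reactive than the 1-alkoxy dienes for which this catalyst type is established, so rate, endo (cis) selectivity and enantioselectivity with an enolisable aldehyde are open. The C2–O1 bond of A2 is both allylic and benzylic and may ionise when the silyl enol ether is hydrolysed. C4 is made last, against the thermodynamic preference, by reagent control.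
- Comparison: the chosen plan is longer and stoichiometric in lithium. Against that, its absolute configuration is purchased, every bond formation is of a long-established type, and the axial C4 hydroxyl follows from the design because C4 is the source of the stereochemistry.

**Alternative 2:** The ring is cut at O1–C6, an oxa-Michael retron.
- Forward step: the ene-dione (E)-1,7-bis(4-benzyloxy-3-methoxyphenyl)hept-4-ene-1,3-dione A4 would cyclise under a cinchona-derived amine–thiourea, the enol oxygen at C2 adding to C6, to give (S)-6-(4-benzyloxy-3-methoxyphenyl)-2-[2-(4-benzyloxy-3-methoxyphenyl)ethyl]-2,3-dihydro-4H-pyran-4-one A5. Hydrogenation of the ring double bond opposite the C6 chain (with loss of the benzyl groups) and equatorial-face ketone reduction would lead to 18.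
- Merits: metal-free, catalytic, short, and the phenols are unveiled in the hydrogenation that sets C2.
- Weak points: only C6 is set in the key step. The closure is reversible, so ring opening can erode the enantiomeric purity of A5. The double bond of a vinylogous ester is slow to hydrogenate, and its saturation creates the hydrogenolysis-prone benzylic C2–O1 bond on the same catalyst and under more forcing conditions than the chosen route needs for debenzylation alone. C4 again comes last by reagent control.
- Comparison: it is similar in length or slightly shorter, but it carries three successive stereochemical risks. In the chosen plan one purchased centre is relayed to C6 by chelation and to C2 by thermodynamics.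

**Alternative 3:** The chain is cut at C3–C4 and C4–C5 around a C4 linchpin.
- Forward step: lithiated 2-(tert-butyldimethylsilyl)-1,3-dithiane A6 would open (R)-2-(4-benzyloxy-3-methoxyphenyl)oxirane A7 at its CH2. HMPA would trigger a Brook rearrangement moving silicon to the C2 oxygen, and the new dithiane anion would open (R)-2-[2-(4-benzyloxy-3-methoxyphenyl)ethyl]oxirane A8. The product is (1S,5R)-1,7-bis(4-benzyloxy-3-methoxyphenyl)-1-(tert-butyldimethylsilyloxy)-3,3-(propane-1,3-diyldithio)heptan-5-ol A9. Sulfonylation of the free C6 hydroxyl, desilylation and displacement by the C2 oxygen with inversion at C6, dithiane hydrolysis to A3, equatorial-face reduction to 17 and hydrogenolysis would follow.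
- Merits: it is a one-flask three-component union like the chosen key step, and C2 and C6 are fixed independently by the building blocks, so neither depends on substrate control.
- Weak points: two enantiopure oxiranes must be made. A7 is a para-alkoxystyrene oxide, which opens partly at the benzylic carbon and racemises easily. Ring closure needs an SN2 inversion at C6. C4 is again set last. The step count is clearly higher.
- Comparison: the chosen plan uses the same dithiane chemistry with one cheap chiral three-carbon unit in place of two bespoke oxiranes, and it places the bought centre at C4, where it controls the other two.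

Key step: step 5

Remark on the chemistry: triol 16 is drawn as its all-syn 1S isomer; the benzylic configuration is erased in step 8, so any 1R epimer is carried along and converges on 17.

## Route

Step 1
Reactants: 1 4-benzyloxy-3-methoxybenzaldehyde; 2 propane-1,3-dithiol
Product: 3 2-(4-benzyloxy-3-methoxyphenyl)-1,3-dithiane
Conditions: 2 (1.1 equiv), BF3·OEt2 (0.2 equiv), CH2Cl2, 0 °C to rt
Reagents that add atoms: none
Why: Lewis-acid-catalysed dithioacetalisation of an aromatic aldehyde (Corey–Seebach dithiane formation); a catalytic amount of BF3·OEt2 at 0 °C should leave the aryl benzyl and methyl ethers intact.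

Step 2
Reactants: 4 3-(4-hydroxy-3-methoxyphenyl)propanoic acid
Product: 5 benzyl 3-(4-benzyloxy-3-methoxyphenyl)propanoate
Conditions: BnBr (2.3 equiv), K2CO3 (3 equiv), DMF, rt to 60 °C
Reagents that add atoms: benzyl bromide, BrCc1ccccc1
Why: Williamson ether synthesis at the phenoxide and O-alkylation of the carboxylate in one operation; the benzyl ester also has the right oxidation level for a one-step reduction to the aldehyde.

Step 3
Reactants: 5 benzyl 3-(4-benzyloxy-3-methoxyphenyl)propanoate
Product: 6 3-(4-benzyloxy-3-methoxyphenyl)propanal
Conditions: i-Bu2AlH (1.1 equiv), CH2Cl2, −78 °C; MeOH, then aq. KNaC4H4O6 (potassium sodium tartrate)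
Reagents that add atoms: none
Why: Partial reduction of an ester with i-Bu2AlH; at −78 °C the tetrahedral aluminium hemiacetal persists and gives the aldehyde only on work-up, and the aryl benzyl ether is inert.

Step 4
Reactants: 6 3-(4-benzyloxy-3-methoxyphenyl)propanal; 2 propane-1,3-dithiol
Product: 7 2-[2-(4-benzyloxy-3-methoxyphenyl)ethyl]-1,3-dithiane
Conditions: 2 (1.1 equiv), BF3·OEt2 (0.2 equiv), CH2Cl2, 0 °C
Reagents that add atoms: none
Why: Lewis-acid-catalysed dithioacetalisation of an aliphatic aldehyde, which is faster than for the aromatic case, so the same mild conditions apply.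

Step 5
Reactants: 3 2-(4-benzyloxy-3-methoxyphenyl)-1,3-dithiane; 8 (R)-epichlorohydrin; 7 2-[2-(4-benzyloxy-3-methoxyphenyl)ethyl]-1,3-dithiane
Product: 13 (S)-1-[2-(4-benzyloxy-3-methoxyphenyl)-1,3-dithian-2-yl]-3-{2-[2-(4-benzyloxy-3-methoxyphenyl)ethyl]-1,3-dithian-2-yl}propan-2-ol, via lithiated aryl dithiane 9 (not isolated), via lithium chloro alkoxide 10 (not isolated), via dithianylmethyl oxirane 11 (not isolated), via lithiated alkyl dithiane 12 (not isolated)
Conditions: 3, n-BuLi (1.0 equiv), THF, −78 to −30 °C; 8 (1.0 equiv), −78 °C, then to 0 °C; 12 (from 7 (1.3 equiv), t-BuLi (1.25 equiv), THF/HMPA 9:1, −78 °C) added by cannula at −78 °C, then to −20 °C; H2O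
Reagents that add atoms: none
Why: Deprotonation of 3 gives the aryl-stabilised anion 9, which should open the oxirane of 8 by SN2 attack at its unsubstituted CH2 (the future C3), the site that organolithium nucleophiles prefer over the chloromethyl carbon at −78 °C. On warming, alkoxide 10 displaces chloride in a 3-exo-tet closure to the terminal oxirane 11, and the more nucleophilic alkyl dithiane anion 12, activated by HMPA, opens 11 at its CH2 (the future C5). The closest known reaction type is the Corey–Seebach alkylation of 2-lithio-1,3-dithianes with epoxides, run here as the established one-flask double alkylation of epichlorohydrin by two different dithiane anions. No ring of the target is closed; the only ring formed is the transient oxirane of 11, which is consumed again. No stereocentre is created: the carbinol carbon comes from 8 and is never a reaction site, and its descriptor changes from R to S only because the ranking of its two CH2 arms changes. The selectivity needed is regiochemical, namely oxirane opening before chloride displacement in the first stage (direct displacement would lead to the enantiomer) and terminal attack in the second; low temperature, the poor chloride leaving group and the unhindered CH2 termini should secure both. Selectivity between the two anions rests on the order of addition and on using 3 and 8 in equal amounts, so that 9 is consumed before 11 appears.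

Step 6
Reactants: 13 (S)-1-[2-(4-benzyloxy-3-methoxyphenyl)-1,3-dithian-2-yl]-3-{2-[2-(4-benzyloxy-3-methoxyphenyl)ethyl]-1,3-dithian-2-yl}propan-2-ol
Product: 14 (S)-1,7-bis(4-benzyloxy-3-methoxyphenyl)-3-hydroxyheptane-1,5-dione
Conditions: MeI (excess), CaCO3, MeCN/H2O 9:1, 45 °C
Reagents that add atoms: water, O
Why: S-alkylative hydrolysis of 1,3-dithianes: methylation gives sulfonium ions that open to thionium ions, which water captures; CaCO3 keeps the medium near neutral so the β-hydroxy ketone should neither dehydrate nor cleave, no oxidant touches the electron-rich rings, and C4 is not involved.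

Step 7
Reactants: 14 (S)-1,7-bis(4-benzyloxy-3-methoxyphenyl)-3-hydroxyheptane-1,5-dione
Product: 16 (1S,3S,5S)-1,7-bis(4-benzyloxy-3-methoxyphenyl)heptane-1,3,5-triol, via diethylborinate 15 (not isolated)
Conditions: Et2BOMe (1.2 equiv), THF/MeOH 4:1, −78 °C; NaBH4 (3 equiv), −78 °C, then 0 °C; AcOH; MeOH co-evaporation
Reagents that add atoms: none
Why: Narasaka–Prasad reduction: borinate 15 holds a carbonyl in a six-membered chelate and external hydride adds axially to give the 1,3-syn diol; the more electrophilic alkyl carbonyl should be reduced first within the chelate, setting the chain carbinol (C6 of the ring) as S, and the para-alkoxyaryl carbonyl is reduced on warming. The benzylic centre may form as a mixture, which is harmless because step 8 passes through the cation.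

Step 8
Reactants: 16 (1S,3S,5S)-1,7-bis(4-benzyloxy-3-methoxyphenyl)heptane-1,3,5-triol
Product: 17 (2S,4S,6S)-2-(4-benzyloxy-3-methoxyphenyl)-6-[2-(4-benzyloxy-3-methoxyphenyl)ethyl]oxan-4-ol
Conditions: p-TsOH·H2O (10 mol %), CH2Cl2 (dilute), 0 °C to rt
Reagents that add atoms: none
Why: Acid-catalysed dehydrative cycloetherification (SN1): the para-benzyloxy ring stabilises the C2 cation, which the C6 hydroxyl captures in a 6-exo-trig closure, the only ring size available since attack by the C4 hydroxyl would give an oxetane. Ionisation is reversible, so the product should settle as the isomer with aryl and side chain both equatorial (2,6-cis, C2 S); C4 and C6 are not touched, and the C4 hydroxyl ends axial.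

Step 9
Reactants: 17 (2S,4S,6S)-2-(4-benzyloxy-3-methoxyphenyl)-6-[2-(4-benzyloxy-3-methoxyphenyl)ethyl]oxan-4-ol
Product: 18 (2S,4S,6S)-2-(4-hydroxy-3-methoxyphenyl)-6-[2-(4-hydroxy-3-methoxyphenyl)ethyl]oxan-4-ol
Conditions: H2 (1 atm), 10% Pd/C (palladium metal on carbon), EtOAc, rt, stopped after uptake of 2 equiv H2
Reagents that add atoms: none
Why: Catalytic hydrogenolysis of aryl benzyl ethers; in a neutral aprotic solvent the ArO–CH2Ph bonds should be cleaved much faster than the ring C2–O1 bond, and no stereocentre is involved.

## Compound list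

1 | 4-benzyloxy-3-methoxybenzaldehyde (O-benzylvanillin) | COc1cc(C=O)ccc1OCc1ccccc1 | starting material
2 | propane-1,3-dithiol | SCCCS | starting material
3 | 2-(4-benzyloxy-3-methoxyphenyl)-1,3-dithiane | COc1cc(C2SCCCS2)ccc1OCc1ccccc1 | intermediate
4 | 3-(4-hydroxy-3-methoxyphenyl)propanoic acid (dihydroferulic acid) | COc1cc(CCC(=O)O)ccc1O | starting material
5 | benzyl 3-(4-benzyloxy-3-methoxyphenyl)propanoate | COc1cc(CCC(=O)OCc2ccccc2)ccc1OCc1ccccc1 | intermediate
6 | 3-(4-benzyloxy-3-methoxyphenyl)propanal | COc1cc(CCC=O)ccc1OCc1ccccc1 | intermediate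
7 | 2-[2-(4-benzyloxy-3-methoxyphenyl)ethyl]-1,3-dithiane | COc1cc(CCC2SCCCS2)ccc1OCc1ccccc1 | intermediate
8 | (R)-epichlorohydrin | ClC[C@H]1CO1 | starting material
9 | 2-lithio-2-(4-benzyloxy-3-methoxyphenyl)-1,3-dithiane | COc1cc(C2([Li])SCCCS2)ccc1OCc1ccccc1 | intermediate
10 | lithium (R)-1-chloro-3-[2-(4-benzyloxy-3-methoxyphenyl)-1,3-dithian-2-yl]propan-2-olate | ClC[C@H](O[Li])CC1(SCCCS1)c1ccc(OCc2ccccc2)c(OC)c1 | intermediate
11 | (R)-2-{[2-(4-benzyloxy-3-methoxyphenyl)-1,3-dithian-2-yl]methyl}oxirane | C1O[C@@H]1CC1(SCCCS1)c1ccc(OCc2ccccc2)c(OC)c1 | intermediate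
12 | 2-lithio-2-[2-(4-benzyloxy-3-methoxyphenyl)ethyl]-1,3-dithiane | COc1cc(CCC2([Li])SCCCS2)ccc1OCc1ccccc1 | intermediate
13 | (S)-1-[2-(4-benzyloxy-3-methoxyphenyl)-1,3-dithian-2-yl]-3-{2-[2-(4-benzyloxy-3-methoxyphenyl)ethyl]-1,3-dithian-2-yl}propan-2-ol | COc1cc(CCC2(SCCCS2)C[C@H](O)CC2(SCCCS2)c2ccc(OCc3ccccc3)c(OC)c2)ccc1OCc1ccccc1 | intermediate
14 | (S)-1,7-bis(4-benzyloxy-3-methoxyphenyl)-3-hydroxyheptane-1,5-dione | COc1cc(CCC(=O)C[C@H](O)CC(=O)c2ccc(OCc3ccccc3)c(OC)c2)ccc1OCc1ccccc1 | intermediate
15 | (S)-1,7-bis(4-benzyloxy-3-methoxyphenyl)-3-(diethylboranyloxy)heptane-1,5-dione | COc1cc(CCC(=O)C[C@H](OB(CC)CC)CC(=O)c2ccc(OCc3ccccc3)c(OC)c2)ccc1OCc1ccccc1 | intermediate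
16 | (1S,3S,5S)-1,7-bis(4-benzyloxy-3-methoxyphenyl)heptane-1,3,5-triol | COc1cc(CC[C@H](O)C[C@H](O)C[C@H](O)c2ccc(OCc3ccccc3)c(OC)c2)ccc1OCc1ccccc1 | intermediate
17 | (2S,4S,6S)-2-(4-benzyloxy-3-methoxyphenyl)-6-[2-(4-benzyloxy-3-methoxyphenyl)ethyl]oxan-4-ol | COc1cc(CC[C@H]2C[C@H](O)C[C@@H](c3ccc(OCc4ccccc4)c(OC)c3)O2)ccc1OCc1ccccc1 | intermediate
18 | (2S,4S,6S)-2-(4-hydroxy-3-methoxyphenyl)-6-[2-(4-hydroxy-3-methoxyphenyl)ethyl]oxan-4-ol | COc1cc(CC[C@H]2C[C@H](O)C[C@@H](c3ccc(O)c(OC)c3)O2)ccc1O | target

## Step count and risks

Total steps: 9. Longest linear sequence: 8 (steps 2 to 9, from 4).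

**Step 5 (key step).**
- What may go wrong: cross-reaction between the two anions and the two electrophiles in one flask (incomplete closure of 10, opening of 11 by leftover 9), and erosion of enantiomeric purity if some 9 displaces chloride directly.
- Fallback: the relay is replaced by a stepwise sequence with isolated intermediates. It sets out from 3 and 8. Lithiated 3 is added to 8 at −78 °C and the mixture is quenched cold with AcOH, so that the neutral chlorohydrin (R)-1-chloro-3-[2-(4-benzyloxy-3-methoxyphenyl)-1,3-dithian-2-yl]propan-2-ol F1 can be purified and its optical purity checked. K2CO3 in MeOH closes F1 to oxirane 11, which is isolated and opened in a separate operation with 12, rejoining the route at 13.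

**Step 7.**
- What may go wrong: poor site selectivity of the first, chelate-controlled hydride transfer. If the aryl carbonyl is reduced first, the boron is tied up and C6 is reduced without control, which the acid closure cannot correct.
- Fallback: ring closure by reductive etherification in place of the benzylic cation, setting out from 14. The reduction is stopped after one hydride transfer (Et2BOMe 1.1 equiv, NaBH4, −78 °C, cold quench) to give (3S,5S)-1,7-bis(4-benzyloxy-3-methoxyphenyl)-3,5-dihydroxyheptan-1-one F2. If the other carbonyl reacts first, the product is the regioisomer (1S,3R)-1,7-bis(4-benzyloxy-3-methoxyphenyl)-1,3-dihydroxyheptan-5-one F3. Each exists in equilibrium with its six-membered hemiketal and each has its new carbinol syn to C4. Et3SiH and TMSOTf in CH2Cl2/MeCN at −78 °C ionise the hemiketal to the cyclic oxocarbenium ion, and axial hydride delivery places the remaining ring substituent cis to the existing one, so both converge on 17.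

**Step 6.**
- What may go wrong: slow release of the hindered dialkyl dithiane, with dehydration or retro-aldol cleavage of the β-hydroxy ketones, or aldol cyclisation of the 1,5-dione, during prolonged warming.
- Fallback: the hydroxyl is masked before unmasking the carbonyls, setting out from 13. Silylation (Et3SiOTf, 2,6-lutidine) gives (S)-triethyl{1-[2-(4-benzyloxy-3-methoxyphenyl)-1,3-dithian-2-yl]-3-{2-[2-(4-benzyloxy-3-methoxyphenyl)ethyl]-1,3-dithian-2-yl}propan-2-yloxy}silane F4. Dithiane hydrolysis then gives (S)-1,7-bis(4-benzyloxy-3-methoxyphenyl)-3-(triethylsilyloxy)heptane-1,5-dione F5, which cannot undergo retro-aldol cleavage. HF·pyridine in THF at 0 °C removes the silyl group and the route is rejoined at 14.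

**Step 9.**
- What may go wrong: hydrogenolytic cleavage of the ring C2–O1 bond, a benzylic ether on an electron-rich ring, in competition with removal of the benzyl groups.
- Fallback: the benzyl groups are removed before any benzylic C–O bond exists, setting out from 14. Hydrogenolysis (H2, Pd/C, EtOAc) gives (S)-3-hydroxy-1,7-bis(4-hydroxy-3-methoxyphenyl)heptane-1,5-dione F6. Narasaka–Prasad reduction with excess Et2BOMe and NaBH4 gives (1S,3S,5S)-1,7-bis(4-hydroxy-3-methoxyphenyl)heptane-1,3,5-triol F7. Catalytic acid then closes the ring through the para-quinone-methide-type cation and the route is rejoined at 18.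

## Further compounds

F1 | step 5 | (R)-1-chloro-3-[2-(4-benzyloxy-3-methoxyphenyl)-1,3-dithian-2-yl]propan-2-ol | ClC[C@H](O)CC1(SCCCS1)c1ccc(OCc2ccccc2)c(OC)c1
F2 | step 7 | (3S,5S)-1,7-bis(4-benzyloxy-3-methoxyphenyl)-3,5-dihydroxyheptan-1-one | COc1cc(CC[C@H](O)C[C@H](O)CC(=O)c2ccc(OCc3ccccc3)c(OC)c2)ccc1OCc1ccccc1
F3 | step 7 | (1S,3R)-1,7-bis(4-benzyloxy-3-methoxyphenyl)-1,3-dihydroxyheptan-5-one | COc1cc(CCC(=O)C[C@H](O)C[C@H](O)c2ccc(OCc3ccccc3)c(OC)c2)ccc1OCc1ccccc1
F4 | step 6 | (S)-triethyl{1-[2-(4-benzyloxy-3-methoxyphenyl)-1,3-dithian-2-yl]-3-{2-[2-(4-benzyloxy-3-methoxyphenyl)ethyl]-1,3-dithian-2-yl}propan-2-yloxy}silane | COc1cc(CCC2(SCCCS2)C[C@H](O[Si](CC)(CC)CC)CC2(SCCCS2)c2ccc(OCc3ccccc3)c(OC)c2)ccc1OCc1ccccc1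
F5 | step 6 | (S)-1,7-bis(4-benzyloxy-3-methoxyphenyl)-3-(triethylsilyloxy)heptane-1,5-dione | COc1cc(CCC(=O)C[C@H](O[Si](CC)(CC)CC)CC(=O)c2ccc(OCc3ccccc3)c(OC)c2)ccc1OCc1ccccc1
F6 | step 9 | (S)-3-hydroxy-1,7-bis(4-hydroxy-3-methoxyphenyl)heptane-1,5-dione | COc1cc(CCC(=O)C[C@H](O)CC(=O)c2ccc(O)c(OC)c2)ccc1O
F7 | step 9 | (1S,3S,5S)-1,7-bis(4-hydroxy-3-methoxyphenyl)heptane-1,3,5-triol | COc1cc(CC[C@H](O)C[C@H](O)C[C@H](O)c2ccc(O)c(OC)c2)ccc1O
A1 | alternative 1 | (E)-1-(4-benzyloxy-3-methoxyphenyl)-3-(triethylsilyloxy)buta-1,3-diene | C=C(O[Si](CC)(CC)CC)/C=C/c1ccc(OCc2ccccc2)c(OC)c1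
A2 | alternative 1 | (2S,6S)-2-(4-benzyloxy-3-methoxyphenyl)-6-[2-(4-benzyloxy-3-methoxyphenyl)ethyl]-4-(triethylsilyloxy)-5,6-dihydro-2H-pyran | COc1cc(CC[C@H]2CC(O[Si](CC)(CC)CC)=C[C@@H](c3ccc(OCc4ccccc4)c(OC)c3)O2)ccc1OCc1ccccc1
A3 | alternative 1 | (2S,6S)-2-(4-benzyloxy-3-methoxyphenyl)-6-[2-(4-benzyloxy-3-methoxyphenyl)ethyl]oxan-4-one | COc1cc(CC[C@H]2CC(=O)C[C@@H](c3ccc(OCc4ccccc4)c(OC)c3)O2)ccc1OCc1ccccc1
A4 | alternative 2 | (E)-1,7-bis(4-benzyloxy-3-methoxyphenyl)hept-4-ene-1,3-dione | COc1cc(CC/C=C/C(=O)CC(=O)c2ccc(OCc3ccccc3)c(OC)c2)ccc1OCc1ccccc1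
A5 | alternative 2 | (S)-6-(4-benzyloxy-3-methoxyphenyl)-2-[2-(4-benzyloxy-3-methoxyphenyl)ethyl]-2,3-dihydro-4H-pyran-4-one | COc1cc(CC[C@H]2CC(=O)C=C(c3ccc(OCc4ccccc4)c(OC)c3)O2)ccc1OCc1ccccc1
A6 | alternative 3 | 2-(tert-butyldimethylsilyl)-1,3-dithiane | CC(C)(C)[Si](C)(C)C1SCCCS1
A7 | alternative 3 | (R)-2-(4-benzyloxy-3-methoxyphenyl)oxirane | C1[C@@H](c2ccc(OCc3ccccc3)c(OC)c2)O1
A8 | alternative 3 | (R)-2-[2-(4-benzyloxy-3-methoxyphenyl)ethyl]oxirane | COc1cc(CC[C@@H]2CO2)ccc1OCc1ccccc1
A9 | alternative 3 | (1S,5R)-1,7-bis(4-benzyloxy-3-methoxyphenyl)-1-(tert-butyldimethylsilyloxy)-3,3-(propane-1,3-diyldithio)heptan-5-ol | COc1cc(CC[C@@H](O)CC2(SCCCS2)C[C@@H](c2ccc(OCc3ccccc3)c(OC)c2)O[Si](C)(C)C(C)(C)C)ccc1OCc1ccccc1
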